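**Overview**

Numbering: lactone carbonyl C1, acyloxy carbon C2, olefin C5=C6, diol carbons C7 and C8, ring-oxygen carbon C9, propyl chain C10–C12.
- Cuts: first the acyl C–O bond of the muconate at O2; then, instead of opening the lactone, C1 is joined to C6 and tin is placed on C5 (retro-fragmentation); finally C6–C7 (aldol) and C5–Sn (conjugate addition).
- Enabling feature: in the ten-membered ring C1 and C6 are bridged by C2–C5 on one side and by C7–C8–C9–O on the other. A C1–C6 bond therefore turns the macrocycle into a cyclohexane (C1–C6) fused to a tetrahydropyran (C1, C6, C7, C8, C9, O), and the shared bond lies exactly between the lactone C=O and the C5=C6 double bond.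
- Forward order: the carbocycle is bought as cyclohexenone; the C7–C12 aldehyde is joined at C6–C7 by stannyl conjugate addition/aldol; the pyran ring closes by hemiketalisation of O9 onto C1; Pb(OAc)4 cleaves C1–C6 and C5–Sn to release the ten-membered E-lactone; the muconate is attached to O2 last.
- Stereochemistry: C2 from lipase resolution of 6-acetoxycyclohexenone; C8 and C9 from (2R,3R)-3-propyloxiranemethanol (C9 inverted in the titanium-mediated opening); C7 from Cornforth–Felkin addition to the α-silyloxy aldehyde; the E olefin from the trans C5-tin/C6-chain relationship, both centres being sacrificial.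

Key step: step 12

Assumption: the lipase is taken to hydrolyse the (R)-acetate faster (carbonyl side acting as the larger group in the usual empirical model for secondary esters), so the (S)-enantiomer is recovered as acetate 3; with an enzyme of opposite preference the (S)-alcohol 4 would be isolated directly and step 3 would fall away.

**Route**

Step 1
Reactants: 1 cyclohex-2-en-1-one
Product: 2 (±)-6-acetoxycyclohex-2-en-1-one
Conditions: Mn(OAc)3·2H2O (2.5 equiv), PhH, reflux (Dean–Stark)
Reagents that add atoms: manganese triacetate dihydrate, CC(=O)[O-].CC(=O)[O-].CC(=O)[O-].[Mn+3].O.O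
Why: Mn(OAc)3-mediated α'-acetoxylation of enones: the trivalent manganese enolate formed on the saturated side delivers acetate to C6 regioselectively, a standard reaction of cyclohexenones that gives the racemic acetate.

Step 2
Reactants: 2 (±)-6-acetoxycyclohex-2-en-1-one
Product: 3 (S)-6-acetoxycyclohex-2-en-1-one
Conditions: Amano lipase PS (Burkholderia cepacia), pH 7 phosphate buffer/MTBE, 25 °C, stopped just past half conversion
Reagents that add atoms: none
Why: Lipase-catalysed kinetic resolution by enantioselective ester hydrolysis, established for α'-acetoxy enones: the (R)-acetate is consumed and, with conversion pushed slightly beyond one half, the remaining (S)-acetate should be of high enantiomeric purity; this is the source of C2 of the target.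

Step 3
Reactants: 3 (S)-6-acetoxycyclohex-2-en-1-one
Product: 4 (S)-6-hydroxycyclohex-2-en-1-one
Conditions: Sc(OTf)3 (cat.), MeOH, 25 °C
Reagents that add atoms: none
Why: Sc(OTf)3-catalysed transesterification with methanol removes acetates that carry a chelating carbonyl neighbour under essentially neutral conditions, so the enolisable α-ketol centre should keep its configuration (basic methanolysis would risk racemisation).

Step 4
Reactants: 4 (S)-6-hydroxycyclohex-2-en-1-one
Product: 5 (S)-6-(triethylsilyloxy)cyclohex-2-en-1-one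
Conditions: TESCl, imidazole, DMF, 0 °C
Reagents that add atoms: chlorotriethylsilane, CC[Si](Cl)(CC)CC
Why: Routine silyl ether formation on the secondary hydroxyl under weakly basic conditions; the stereocentre is not involved.

Step 5
Reactants: 6 (2R,3R)-3-propyloxiranemethanol
Product: 7 (2R,3S)-3-(4-methoxybenzyloxy)hexane-1,2-diol
Conditions: 4-MeOC6H4CH2OH (3 equiv), Ti(OiPr)4 (1.5 equiv), PhMe, 70 °C; aq. tartaric acid work-up
Reagents that add atoms: 4-methoxybenzyl alcohol, COc1ccc(CO)cc1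
Why: Ti(OiPr)4-mediated regioselective opening of a 2,3-epoxy alcohol: the titanium-bound epoxy alkoxide is attacked by the alcohol at C3 in an SN2 fashion, so C3 (later C9) is inverted, C2 (later C8) is untouched and the erythro 3-alkoxy-1,2-diol results.

Step 6
Reactants: 7 (2R,3S)-3-(4-methoxybenzyloxy)hexane-1,2-diol
Product: 8 (2R,3S)-1,2-bis(tert-butyldimethylsilyloxy)-3-(4-methoxybenzyloxy)hexane
Conditions: TBSCl (2.5 equiv), imidazole, DMF, 25 to 40 °C
Reagents that add atoms: tert-butylchlorodimethylsilane, CC(C)(C)[Si](C)(C)Cl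
Why: Exhaustive silylation of the primary and the secondary hydroxyl under standard conditions; stereocentres untouched.

Step 7
Reactants: 8 (2R,3S)-1,2-bis(tert-butyldimethylsilyloxy)-3-(4-methoxybenzyloxy)hexane
Product: 9 (2R,3S)-2-(tert-butyldimethylsilyloxy)-3-(4-methoxybenzyloxy)hexan-1-ol
Conditions: HF·pyridine, pyridine, THF, 0 °C
Reagents that add atoms: none
Why: Rate-based selective cleavage of the primary TBS ether with pyridine-buffered HF·pyridine, a standard differentiation of primary from secondary silyl ethers; the PMB ether is inert.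

Step 8
Reactants: 9 (2R,3S)-2-(tert-butyldimethylsilyloxy)-3-(4-methoxybenzyloxy)hexan-1-ol
Product: 10 (2S,3S)-2-(tert-butyldimethylsilyloxy)-3-(4-methoxybenzyloxy)hexanal
Conditions: Dess–Martin periodinane, pyridine, CH2Cl2, 0 to 25 °C
Reagents that add atoms: none
Why: Dess–Martin oxidation of the primary alcohol under buffered, non-enolising conditions, so the α-silyloxy stereocentre should not epimerise; the aldehyde is used at once.

Step 9
Reactants: 5 (S)-6-(triethylsilyloxy)cyclohex-2-en-1-one; 10 (2S,3S)-2-(tert-butyldimethylsilyloxy)-3-(4-methoxybenzyloxy)hexanal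
Product: 12 (2S,3S,6S)-2-[(1R,2R,3S)-2-(tert-butyldimethylsilyloxy)-1-hydroxy-3-(4-methoxybenzyloxy)hexyl]-6-(triethylsilyloxy)-3-(tributylstannyl)cyclohexan-1-one, via lithium enolate 11 (not isolated)
Conditions: Bu3SnH, LiN(iPr)2, THF, 0 °C; then 5, −78 °C; then 10, −78 °C; AcOH quench at −78 °C
Reagents that add atoms: tributyltin hydride, CCCC[SnH](CCCC)CCCC
Why: Conjugate addition of a stannyllithium to the enone followed by aldol trapping of the regiodefined lithium enolate (three-component coupling): tin adds axially to C5, the aldehyde then approaches C6 anti to the bulky stannyl group (C5/C6 trans), and attack on the Cornforth–Felkin face of the α-silyloxy aldehyde through a chair Zimmerman–Traxler transition state sets C7 anti to the C8 silyloxy group; the configuration of C5 relative to C2 is immaterial because C5 and C6 are erased in step 12.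

Step 10
Reactants: 12 (2S,3S,6S)-2-[(1R,2R,3S)-2-(tert-butyldimethylsilyloxy)-1-hydroxy-3-(4-methoxybenzyloxy)hexyl]-6-(triethylsilyloxy)-3-(tributylstannyl)cyclohexan-1-one
Product: 13 (2S,3S,6S)-2-[(1R,2S,3S)-1,2-bis(tert-butyldimethylsilyloxy)-3-(4-methoxybenzyloxy)hexyl]-6-(triethylsilyloxy)-3-(tributylstannyl)cyclohexan-1-one
Conditions: TBSOTf, 2,6-lutidine, CH2Cl2, −78 to −40 °C
Reagents that add atoms: tert-butyldimethylsilyl trifluoromethanesulfonate, CC(C)(C)[Si](C)(C)OS(=O)(=O)C(F)(F)F
Why: Silylation of the hindered secondary β-hydroxyl with the reactive TBSOTf/2,6-lutidine pair at low temperature, which should neither enolise the ketone nor provoke retro-aldol cleavage; it masks the only other oxygen that is γ to tin.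

Step 11
Reactants: 13 (2S,3S,6S)-2-[(1R,2S,3S)-1,2-bis(tert-butyldimethylsilyloxy)-3-(4-methoxybenzyloxy)hexyl]-6-(triethylsilyloxy)-3-(tributylstannyl)cyclohexan-1-one
Product: 15 (2S,3S,4R,4aS,5S,8S,8aS)-3,4-bis(tert-butyldimethylsilyloxy)-2-propyl-8-(triethylsilyloxy)-5-(tributylstannyl)octahydro-2H-chromen-8a-ol, via hydroxy ketone 14 (not isolated)
Conditions: DDQ, CH2Cl2/pH 7 phosphate buffer, 0 °C
Reagents that add atoms: none
Why: Oxidative cleavage of the PMB ether by DDQ in wet, buffered CH2Cl2 (silyl ethers and the tetraalkylstannane should be inert), after which the freed C9 hydroxyl adds to the inductively activated C1 ketone in a reversible 6-exo-trig hemiketalisation; the hemiketal carbon is set under thermodynamic control (trans ring fusion, axial anomeric hydroxyl).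

Step 12
Reactants: 15 (2S,3S,4R,4aS,5S,8S,8aS)-3,4-bis(tert-butyldimethylsilyloxy)-2-propyl-8-(triethylsilyloxy)-5-(tributylstannyl)octahydro-2H-chromen-8a-ol
Product: 17 (2S,5E,7R,8S,9S)-7,8-bis(tert-butyldimethylsilyloxy)-2-(triethylsilyloxy)dodec-5-en-9-olide, via lead alkoxide 16 (not isolated)
Conditions: Pb(OAc)4 (1.3 equiv), CaCO3, PhH, 25 to 60 °C
Reagents that add atoms: none
Why: The hemiketal hydroxyl of 15 exchanges for acetate on tetravalent lead to give alkoxide 16, which collapses heterolytically: the C5–Sn σ bond feeds into C5–C6, the shared C1–C6 bond breaks, C1 becomes the lactone carbonyl, and lead departs as Pb(OAc)2 (divalent lead) while tin leaves as Bu3SnOAc. The closest known reaction type is the Pb(OAc)4-induced oxidative Grob-type 1,4-fragmentation of γ-stannyl alcohols, which has been applied to hemiketals of 3-stannylcyclohexanones to give ring-expanded alkenyl lactones. No ring is closed in this step: the ten-membered lactone appears when the bond common to the cyclohexane and tetrahydropyran rings is cut, the only closure (6-exo-trig hemiketalisation) having been made in step 11. No stereocentre is created; the new stereo element is the C5=C6 geometry, which is E because in the chair the equatorial C5–Sn bond is antiperiplanar to C1–C6 and the equatorial C6–C7 bond is antiperiplanar to C5–C4, so C4 and C7 end up trans. The step needs E over Z and cleavage of C1–C6 rather than C1–C2 or C6–C7: the first is secured by the trans C5/C6 relationship set in step 9, the second by the fact that only C1–C6 is assisted by tin and that the hydroxyls on C2 and C7 are silylated.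

Step 13
Reactants: 17 (2S,5E,7R,8S,9S)-7,8-bis(tert-butyldimethylsilyloxy)-2-(triethylsilyloxy)dodec-5-en-9-olide
Product: 18 (2S,5E,7R,8S,9S)-7,8-bis(tert-butyldimethylsilyloxy)-2-hydroxydodec-5-en-9-olide
Conditions: HF·pyridine, pyridine, THF, 0 °C
Reagents that add atoms: none
Why: Selective desilylation: a triethylsilyl ether is cleaved much faster than secondary TBS ethers by pyridine-buffered HF·pyridine, and the buffered medium should leave the lactone and the C2 configuration intact.

Step 14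
Reactants: 19 trans,trans-muconic acid [(2E,4E)-hexa-2,4-dienedioic acid]
Product: 20 (2E,4E)-6-oxo-6-[2-(trimethylsilyl)ethoxy]hexa-2,4-dienoic acid
Conditions: Me3SiCH2CH2OH (1 equiv), 19 (3 equiv), DCC, DMAP (cat.), DMF, 0 to 25 °C
Reagents that add atoms: 2-(trimethylsilyl)ethanol, C[Si](C)(C)CCO
Why: Steglich esterification run with the diacid in excess so that the monoester predominates statistically over the diester; the acidic monoester is separated from neutral diester and poorly soluble diacid by extraction and chromatography.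

Step 15
Reactants: 18 (2S,5E,7R,8S,9S)-7,8-bis(tert-butyldimethylsilyloxy)-2-hydroxydodec-5-en-9-olide; 20 (2E,4E)-6-oxo-6-[2-(trimethylsilyl)ethoxy]hexa-2,4-dienoic acid
Product: 21 (2S,5E,7R,8S,9S)-7,8-bis(tert-butyldimethylsilyloxy)-2-{(2E,4E)-6-oxo-6-[2-(trimethylsilyl)ethoxy]hexa-2,4-dienoyloxy}dodec-5-en-9-olide
Conditions: DIC, DMAP (0.2 equiv), CH2Cl2, −20 to 0 °C
Reagents that add atoms: none
Why: Steglich esterification (carbodiimide with catalytic DMAP) acylates the C2 hydroxyl with retention, since the C2–O bond is not broken; low temperature and substoichiometric DMAP are chosen to avoid epimerisation of the now more acidic C2–H and isomerisation of the dienoate.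

Step 16
Reactants: 21 (2S,5E,7R,8S,9S)-7,8-bis(tert-butyldimethylsilyloxy)-2-{(2E,4E)-6-oxo-6-[2-(trimethylsilyl)ethoxy]hexa-2,4-dienoyloxy}dodec-5-en-9-olide
Product: 22 (2S,5E,7R,8R,9S)-2-[(2E,4E)-5-carboxypenta-2,4-dienoyloxy]-7,8-dihydroxydodec-5-en-9-olide (CNP0476488.2)
Conditions: TBAF/AcOH (1:1, excess), THF, 0 to 25 °C
Reagents that add atoms: none
Why: Fluoride-induced desilylation removes both TBS ethers and fragments the 2-(trimethylsilyl)ethyl ester (loss of ethene and Me3SiF), while the acetic acid buffer keeps the medium close to neutral so that the lactone, the α-acyloxy ester and the free vicinal diol should survive.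

**Compound list**

1 | cyclohex-2-en-1-one | O=C1C=CCCC1 | starting material
2 | (±)-6-acetoxycyclohex-2-en-1-one | CC(=O)OC1CCC=CC1=O | intermediate
3 | (S)-6-acetoxycyclohex-2-en-1-one | O=C1[C@@H](OC(C)=O)CCC=C1 | intermediate
4 | (S)-6-hydroxycyclohex-2-en-1-one | O=C1[C@@H](O)CCC=C1 | intermediate
5 | (S)-6-(triethylsilyloxy)cyclohex-2-en-1-one (target C1–C6 with the C2 stereocentre) | O=C1[C@@H](O[Si](CC)(CC)CC)CCC=C1 | intermediate
6 | (2R,3R)-3-propyloxiranemethanol (D-tartrate Sharpless epoxide of (E)-hex-2-en-1-ol) | CCC[C@H]1O[C@@H]1CO | starting material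
7 | (2R,3S)-3-(4-methoxybenzyloxy)hexane-1,2-diol (erythro) | CCC[C@H](OCc1ccc(OC)cc1)[C@H](O)CO | intermediate
8 | (2R,3S)-1,2-bis(tert-butyldimethylsilyloxy)-3-(4-methoxybenzyloxy)hexane | CCC[C@H](OCc1ccc(OC)cc1)[C@H](O[Si](C)(C)C(C)(C)C)CO[Si](C)(C)C(C)(C)C | intermediate
9 | (2R,3S)-2-(tert-butyldimethylsilyloxy)-3-(4-methoxybenzyloxy)hexan-1-ol | CCC[C@H](OCc1ccc(OC)cc1)[C@H](O[Si](C)(C)C(C)(C)C)CO | intermediate
10 | (2S,3S)-2-(tert-butyldimethylsilyloxy)-3-(4-methoxybenzyloxy)hexanal (target C7–C12) | CCC[C@H](OCc1ccc(OC)cc1)[C@H](O[Si](C)(C)C(C)(C)C)C=O | intermediate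
11 | lithium (3S,6S)-6-(triethylsilyloxy)-3-(tributylstannyl)cyclohex-1-en-1-olate | [Li]OC1=C[C@@H]([Sn](CCCC)(CCCC)CCCC)CC[C@@H]1O[Si](CC)(CC)CC | intermediate (not isolated)
12 | (2S,3S,6S)-2-[(1R,2R,3S)-2-(tert-butyldimethylsilyloxy)-1-hydroxy-3-(4-methoxybenzyloxy)hexyl]-6-(triethylsilyloxy)-3-(tributylstannyl)cyclohexan-1-one (aldol adduct; tin and side chain trans) | O=C1[C@@H](O[Si](CC)(CC)CC)CC[C@H]([Sn](CCCC)(CCCC)CCCC)[C@H]1[C@@H](O)[C@@H](O[Si](C)(C)C(C)(C)C)[C@@H](OCc1ccc(OC)cc1)CCC | intermediate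
13 | (2S,3S,6S)-2-[(1R,2S,3S)-1,2-bis(tert-butyldimethylsilyloxy)-3-(4-methoxybenzyloxy)hexyl]-6-(triethylsilyloxy)-3-(tributylstannyl)cyclohexan-1-one | O=C1[C@@H](O[Si](CC)(CC)CC)CC[C@H]([Sn](CCCC)(CCCC)CCCC)[C@H]1[C@@H](O[Si](C)(C)C(C)(C)C)[C@@H](O[Si](C)(C)C(C)(C)C)[C@@H](OCc1ccc(OC)cc1)CCC | intermediate
14 | (2S,3S,6S)-2-[(1R,2S,3S)-1,2-bis(tert-butyldimethylsilyloxy)-3-hydroxyhexyl]-6-(triethylsilyloxy)-3-(tributylstannyl)cyclohexan-1-one (δ-hydroxy ketone) | O=C1[C@@H](O[Si](CC)(CC)CC)CC[C@H]([Sn](CCCC)(CCCC)CCCC)[C@H]1[C@@H](O[Si](C)(C)C(C)(C)C)[C@@H](O[Si](C)(C)C(C)(C)C)[C@@H](O)CCC | intermediate (not isolated)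
15 | (2S,3S,4R,4aS,5S,8S,8aS)-3,4-bis(tert-butyldimethylsilyloxy)-2-propyl-8-(triethylsilyloxy)-5-(tributylstannyl)octahydro-2H-chromen-8a-ol (trans-fused stannyl hemiketal) | O[C@]12O[C@@H](CCC)[C@H](O[Si](C)(C)C(C)(C)C)[C@H](O[Si](C)(C)C(C)(C)C)[C@@H]1[C@@H]([Sn](CCCC)(CCCC)CCCC)CC[C@@H]2O[Si](CC)(CC)CC | intermediate
16 | lead triacetate alkoxide of hemiketal 15 (O8a–Pb(OAc)3; carbon framework arranged as in 15) | CC(=O)O[Pb](OC(C)=O)(OC(C)=O)O[C@]12O[C@@H](CCC)[C@H](O[Si](C)(C)C(C)(C)C)[C@H](O[Si](C)(C)C(C)(C)C)[C@@H]1[C@@H]([Sn](CCCC)(CCCC)CCCC)CC[C@@H]2O[Si](CC)(CC)CC | intermediate (not isolated)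
17 | (2S,5E,7R,8S,9S)-7,8-bis(tert-butyldimethylsilyloxy)-2-(triethylsilyloxy)dodec-5-en-9-olide | CCC[C@@H]1OC(=O)[C@@H](O[Si](CC)(CC)CC)CC/C=C/[C@@H](O[Si](C)(C)C(C)(C)C)[C@H]1O[Si](C)(C)C(C)(C)C | intermediate
18 | (2S,5E,7R,8S,9S)-7,8-bis(tert-butyldimethylsilyloxy)-2-hydroxydodec-5-en-9-olide | CCC[C@@H]1OC(=O)[C@@H](O)CC/C=C/[C@@H](O[Si](C)(C)C(C)(C)C)[C@H]1O[Si](C)(C)C(C)(C)C | intermediate
19 | trans,trans-muconic acid | OC(=O)/C=C/C=C/C(=O)O | starting material
20 | (2E,4E)-6-oxo-6-[2-(trimethylsilyl)ethoxy]hexa-2,4-dienoic acid | C[Si](C)(C)CCOC(=O)/C=C/C=C/C(=O)O | intermediate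
21 | (2S,5E,7R,8S,9S)-7,8-bis(tert-butyldimethylsilyloxy)-2-{(2E,4E)-6-oxo-6-[2-(trimethylsilyl)ethoxy]hexa-2,4-dienoyloxy}dodec-5-en-9-olide | CCC[C@@H]1OC(=O)[C@@H](OC(=O)/C=C/C=C/C(=O)OCC[Si](C)(C)C)CC/C=C/[C@@H](O[Si](C)(C)C(C)(C)C)[C@H]1O[Si](C)(C)C(C)(C)C | intermediate
22 | (2S,5E,7R,8R,9S)-2-[(2E,4E)-5-carboxypenta-2,4-dienoyloxy]-7,8-dihydroxydodec-5-en-9-olide | CCC[C@@H]1OC(=O)[C@@H](OC(=O)/C=C/C=C/C(=O)O)CC/C=C/[C@@H](O)[C@H]1O | target

**Step count and risks**

Total steps: 16. Longest linear sequence: 11 steps (1 to 22 through steps 1–4, 9–13, 15 and 16; the branch from 6 through steps 5–8 is equally long).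

Steps most likely to fail:

1. Step 12 (oxidative fragmentation). The lead alkoxide may form too slowly if the hemiketal is only sparsely populated beside the open hydroxy ketone. The carbocycle may react from a conformer in which C5–Sn is not antiperiplanar to C1–C6 (no fragmentation, or Z olefin). The oxidant may instead cleave C1–C2. Fallback, from aldehyde 10 back to lactone 17, closing the ring by olefin metathesis across C5=C6: CH2=CHMgBr is added to 10 (THF, −78 °C, Felkin control) to give (3R,4R,5S)-4-(tert-butyldimethylsilyloxy)-5-(4-methoxybenzyloxy)oct-1-en-3-ol F1. Silylation (TBSOTf, 2,6-lutidine) gives (3R,4S,5S)-3,4-bis(tert-butyldimethylsilyloxy)-5-(4-methoxybenzyloxy)oct-1-ene F2, and DDQ frees (3R,4S,5S)-3,4-bis(tert-butyldimethylsilyloxy)oct-1-en-5-ol F3. The acid half comes from commercial methyl (S)-glycidate: CuI-catalysed opening with allylmagnesium bromide gives methyl (S)-2-hydroxyhex-5-enoate F4, TESCl/imidazole gives methyl (S)-2-(triethylsilyloxy)hex-5-enoate F5, and LiOH hydrolysis gives (S)-2-(triethylsilyloxy)hex-5-enoic acid F6. Carbodiimide esterification of F3 with F6 gives (3R,4S,5S)-3,4-bis(tert-butyldimethylsilyloxy)oct-1-en-5-yl (S)-2-(triethylsilyloxy)hex-5-enoate F7. Ring-closing metathesis with the second-generation Grubbs catalyst in dilute CH2Cl2 would then give 17; the olefin geometry of the ten-membered ring would have to be steered by the choice of ruthenium carbene.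

2. Step 9 (stannyl addition/aldol). Facial selectivity at the aldehyde may erode when the chair transition state demanded by the tin-bearing enolate opposes the Cornforth–Felkin preference, which happens for the enolate with tin cis to the C2 silyloxy group. Retro-aldol equilibration or loss of the stannyl anion from the enolate may add to this. Fallback, from enone 5 and aldehyde 10 back to ketone 13, creating C7 with an sp2 nucleophile that has no neighbouring stereocentre and bringing tin in afterwards: α-iodination of 5 (I2, pyridine, CH2Cl2) gives (S)-2-iodo-6-(triethylsilyloxy)cyclohex-2-en-1-one F8. Nozaki–Hiyama–Kishi coupling with 10 (CrCl2, cat. NiCl2, DMF) gives (S)-2-[(1R,2R,3S)-2-(tert-butyldimethylsilyloxy)-1-hydroxy-3-(4-methoxybenzyloxy)hexyl]-6-(triethylsilyloxy)cyclohex-2-en-1-one F9, with the 7,8-anti relationship expected for Felkin addition. TBSOTf/2,6-lutidine gives (S)-2-[(1R,2S,3S)-1,2-bis(tert-butyldimethylsilyloxy)-3-(4-methoxybenzyloxy)hexyl]-6-(triethylsilyloxy)cyclohex-2-en-1-one F10. Conjugate addition of Bu3SnLi (THF, −78 °C) and protonation at −78 °C is expected to give first the cis ketone (2R,3S,6S)-2-[(1R,2S,3S)-1,2-bis(tert-butyldimethylsilyloxy)-3-(4-methoxybenzyloxy)hexyl]-6-(triethylsilyloxy)-3-(tributylstannyl)cyclohexan-1-one F11. Brief treatment with catalytic DBU at 0 °C should equilibrate it to the diequatorial trans ketone 13; loss of the β-silyloxy group and epimerisation at C2 would need to be watched.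

3. Step 16 (global deprotection). The two hindered vicinal TBS ethers may be cleaved only slowly, while the α-acyloxy lactone suffers acyl migration, lactone opening or C2 epimerisation in the fluoride medium. Fallback, from 19 and 18 back to 22, avoiding basic fluoride by masking the distal carboxyl as an allyl ester: mono-esterification of 19 with allyl alcohol (DCC, DMAP, DMF) gives (2E,4E)-6-(allyloxy)-6-oxohexa-2,4-dienoic acid F12. Coupling with 18 (DIC, DMAP) gives (2S,5E,7R,8S,9S)-2-[(2E,4E)-6-(allyloxy)-6-oxohexa-2,4-dienoyloxy]-7,8-bis(tert-butyldimethylsilyloxy)dodec-5-en-9-olide F13. HF·pyridine in THF/pyridine removes both TBS ethers to give (2S,5E,7R,8R,9S)-2-[(2E,4E)-6-(allyloxy)-6-oxohexa-2,4-dienoyloxy]-7,8-dihydroxydodec-5-en-9-olide F14. Pd(PPh3)4 (zerovalent palladium) with morpholine then transfers the allyl group to the amine and releases 22.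

**Further compounds**

F1 | step 12 | (3R,4R,5S)-4-(tert-butyldimethylsilyloxy)-5-(4-methoxybenzyloxy)oct-1-en-3-ol | C=C[C@@H](O)[C@@H](O[Si](C)(C)C(C)(C)C)[C@@H](OCc1ccc(OC)cc1)CCC
F2 | step 12 | (3R,4S,5S)-3,4-bis(tert-butyldimethylsilyloxy)-5-(4-methoxybenzyloxy)oct-1-ene | C=C[C@@H](O[Si](C)(C)C(C)(C)C)[C@@H](O[Si](C)(C)C(C)(C)C)[C@@H](OCc1ccc(OC)cc1)CCC
F3 | step 12 | (3R,4S,5S)-3,4-bis(tert-butyldimethylsilyloxy)oct-1-en-5-ol | C=C[C@@H](O[Si](C)(C)C(C)(C)C)[C@@H](O[Si](C)(C)C(C)(C)C)[C@@H](O)CCC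
F4 | step 12 | methyl (S)-2-hydroxyhex-5-enoate | COC(=O)[C@@H](O)CCC=C
F5 | step 12 | methyl (S)-2-(triethylsilyloxy)hex-5-enoate | COC(=O)[C@@H](O[Si](CC)(CC)CC)CCC=C
F6 | step 12 | (S)-2-(triethylsilyloxy)hex-5-enoic acid | OC(=O)[C@@H](O[Si](CC)(CC)CC)CCC=C
F7 | step 12 | (3R,4S,5S)-3,4-bis(tert-butyldimethylsilyloxy)oct-1-en-5-yl (S)-2-(triethylsilyloxy)hex-5-enoate | C=C[C@@H](O[Si](C)(C)C(C)(C)C)[C@@H](O[Si](C)(C)C(C)(C)C)[C@H](CCC)OC(=O)[C@@H](O[Si](CC)(CC)CC)CCC=C
F8 | step 9 | (S)-2-iodo-6-(triethylsilyloxy)cyclohex-2-en-1-one | O=C1[C@@H](O[Si](CC)(CC)CC)CCC=C1I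
F9 | step 9 | (S)-2-[(1R,2R,3S)-2-(tert-butyldimethylsilyloxy)-1-hydroxy-3-(4-methoxybenzyloxy)hexyl]-6-(triethylsilyloxy)cyclohex-2-en-1-one | O=C1[C@@H](O[Si](CC)(CC)CC)CCC=C1[C@@H](O)[C@@H](O[Si](C)(C)C(C)(C)C)[C@@H](OCc1ccc(OC)cc1)CCC
F10 | step 9 | (S)-2-[(1R,2S,3S)-1,2-bis(tert-butyldimethylsilyloxy)-3-(4-methoxybenzyloxy)hexyl]-6-(triethylsilyloxy)cyclohex-2-en-1-one | O=C1[C@@H](O[Si](CC)(CC)CC)CCC=C1[C@@H](O[Si](C)(C)C(C)(C)C)[C@@H](O[Si](C)(C)C(C)(C)C)[C@@H](OCc1ccc(OC)cc1)CCC
F11 | step 9 | (2R,3S,6S)-2-[(1R,2S,3S)-1,2-bis(tert-butyldimethylsilyloxy)-3-(4-methoxybenzyloxy)hexyl]-6-(triethylsilyloxy)-3-(tributylstannyl)cyclohexan-1-one | O=C1[C@@H](O[Si](CC)(CC)CC)CC[C@H]([Sn](CCCC)(CCCC)CCCC)[C@@H]1[C@@H](O[Si](C)(C)C(C)(C)C)[C@@H](O[Si](C)(C)C(C)(C)C)[C@@H](OCc1ccc(OC)cc1)CCC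
F12 | step 16 | (2E,4E)-6-(allyloxy)-6-oxohexa-2,4-dienoic acid | C=CCOC(=O)/C=C/C=C/C(=O)O
F13 | step 16 | (2S,5E,7R,8S,9S)-2-[(2E,4E)-6-(allyloxy)-6-oxohexa-2,4-dienoyloxy]-7,8-bis(tert-butyldimethylsilyloxy)dodec-5-en-9-olide | CCC[C@@H]1OC(=O)[C@@H](OC(=O)/C=C/C=C/C(=O)OCC=C)CC/C=C/[C@@H](O[Si](C)(C)C(C)(C)C)[C@H]1O[Si](C)(C)C(C)(C)C
F14 | step 16 | (2S,5E,7R,8R,9S)-2-[(2E,4E)-6-(allyloxy)-6-oxohexa-2,4-dienoyloxy]-7,8-dihydroxydodec-5-en-9-olide | CCC[C@@H]1OC(=O)[C@@H](OC(=O)/C=C/C=C/C(=O)OCC=C)CC/C=C/[C@@H](O)[C@H]1O
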